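**Retrosynthetic overview**
- Both pyranone rings are opened at O1–C2 and O1'–C2' to a bis(ortho-methoxyaryl ynone), handled as its pyrrolidine enaminone. The C4–C3 and C4'–C3' bonds are then cut to a 2,2'-diformyl-tetramethoxybiphenyl and lithiated 4-phenylbut-1-yne.
- Feature the strategy rests on: in ring A (benzo ring of the 6-hydroxy half) C5 and C4a are adjacent, and each sits next to an oxygen-bearing carbon (C6–OH and C8a–O1). They are therefore the two ends of the triple bond of a symmetrical 3,6-dimethoxybenzyne.
- Key disconnection: C5–C5' and C4a–C4 are made in one operation from the ring B aryllithium (from 2,3-dimethoxybenzaldehyde), the aryne (from 2-bromo-1,4-dimethoxybenzene) and DMF.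
- Ring order: both benzene rings are bought, the biaryl bond is made first, and the two pyranone rings are closed together in the last step.

Key step: step 3

Assumption: the target is drawn without a stereodescriptor, so the C5–C5' axis is treated as configurationally undefined; no stereocentre has to be set.

**Step 1**
Reactants: 1 2,3-dimethoxybenzaldehyde
Product: 2 6-bromo-2,3-dimethoxybenzaldehyde
Conditions: NBS, DMF, rt
Reagents that add atoms: N-bromosuccinimide, O=C1CCC(=O)N1Br
Why: Electrophilic aromatic bromination; the conjugated 3-methoxy group directs para to C6 (the 2-methoxy group is twisted out of plane between two neighbours), the established outcome for this aldehyde with NBS in DMF.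

**Step 2**
Reactants: 2 6-bromo-2,3-dimethoxybenzaldehyde
Product: 3 1-bromo-2-(dimethoxymethyl)-3,4-dimethoxybenzene
Conditions: HC(OMe)3, MeOH, cat. p-TsOH, reflux; Et3N quench
Reagents that add atoms: trimethyl orthoformate, COC(OC)OC; methanol, CO
Why: Acid-catalysed acetalization driven by the orthoformate as water scavenger should mask the aldehyde against organolithiums and give a chelating ortho group for the aryllithium.

**Step 3**
Reactants: 3 1-bromo-2-(dimethoxymethyl)-3,4-dimethoxybenzene; 4 2-bromo-1,4-dimethoxybenzene; 5 N,N-dimethylformamide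
Product: 11 2'-(dimethoxymethyl)-3,3',4',6-tetramethoxybiphenyl-2-carbaldehyde, via aryllithium 6 (not isolated), via lithiated bromoarene 7 (not isolated), via 3,6-dimethoxybenzyne 8 (not isolated), via biaryllithium 9 (not isolated), via lithium hemiaminolate 10 (not isolated)
Conditions: flask 1: 3 (1.5 equiv), t-BuLi (3.0 equiv), THF, −78 °C; flask 2: lithium 2,2,6,6-tetramethylpiperidide (LiTMP, from 2,2,6,6-tetramethylpiperidine and n-BuLi), THF, then 4 (1.0 equiv), −78 °C, 1 h; cannulate flask 1 into flask 2 at −78 °C, warm slowly to −10 °C; recool to −78 °C, DMF (excess), to 0 °C; H2O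
Reagents that add atoms: none
Why: Bromine–lithium exchange on 3 gives aryllithium 6, while LiTMP separately removes the proton of 4 that lies between bromine and methoxy to give 7, which is kept at −78 °C until all of 4 is metallated. On mixing and slow warming, 7 loses LiBr to release the symmetrical aryne 8, 6 adds across the strained triple bond (C5–C5'), and the resulting biaryllithium 9 is formylated by DMF through hemiaminolate 10 (C4a–C4), which collapses to the aldehyde on aqueous work-up. The closest known reaction type is the addition of an aryllithium or aryl Grignard reagent to an aryne generated from an ortho-metallated haloarene, followed by electrophilic quench of the 2-metallated biaryl. No ring is closed and no stereocentre is formed, and because the aryne is symmetrical both modes of addition give the same regioisomer. The selectivity needed is chemoselectivity: 6 must add to 8 faster than 7 or 9 do and must not undergo bromine–lithium exchange with the aryne precursor. This should be secured by complete pre-metallation of 4 (exchange at the bromine of 7 would require a vicinal dianion), by gradual thermal release of 8 into an excess of 6, and by the lower nucleophilicity of the doubly ortho-flanked anions 7 and 9, the latter stabilised by its ortho methoxy group.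

**Step 4**
Reactants: 11 2'-(dimethoxymethyl)-3,3',4',6-tetramethoxybiphenyl-2-carbaldehyde
Product: 12 3,3',4',6-tetramethoxybiphenyl-2,2'-dicarbaldehyde
Conditions: 2 M aq. HCl, THF, rt
Reagents that add atoms: water, O
Why: Acid-catalysed acetal hydrolysis should unveil the second formyl group, the aryl methyl ethers and the biaryl being inert to dilute acid.

**Step 5**
Reactants: 12 3,3',4',6-tetramethoxybiphenyl-2,2'-dicarbaldehyde; 13 4-phenylbut-1-yne
Product: 15 1,1'-(3,3',4',6-tetramethoxybiphenyl-2,2'-diyl)bis(5-phenylpent-2-yn-1-ol), via lithium acetylide 14 (not isolated)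
Conditions: 13 (3 equiv), n-BuLi, THF, −78 °C; then 12, −78 → 0 °C; H2O
Reagents that add atoms: none
Why: 1,2-Addition of a lithium acetylide to aromatic aldehydes; the slim nucleophile in excess should reach both hindered formyl groups, and the two carbinol centres, formed without control as a diastereomer mixture, are erased in step 6.

**Step 6**
Reactants: 15 1,1'-(3,3',4',6-tetramethoxybiphenyl-2,2'-diyl)bis(5-phenylpent-2-yn-1-ol)
Product: 16 1,1'-(3,3',4',6-tetramethoxybiphenyl-2,2'-diyl)bis(5-phenylpent-2-yn-1-one)
Conditions: Dess–Martin periodinane (3 equiv), CH2Cl2, rt; aq. Na2S2O3/NaHCO3 work-up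
Reagents that add atoms: none
Why: Dess–Martin oxidation of secondary benzylic propargylic alcohols to ynones is mild and neutral and should converge all diastereomers to one bis-ynone.

**Step 7**
Reactants: 16 1,1'-(3,3',4',6-tetramethoxybiphenyl-2,2'-diyl)bis(5-phenylpent-2-yn-1-one)
Product: 17 (2E,2'E)-1,1'-(3,3',4',6-tetramethoxybiphenyl-2,2'-diyl)bis[5-phenyl-3-(pyrrolidin-1-yl)pent-2-en-1-one]
Conditions: pyrrolidine (3 equiv), EtOH, rt
Reagents that add atoms: pyrrolidine, C1CCNC1
Why: Aza-Michael addition of a secondary amine to an ynone should give the vinylogous amide (E expected, the geometry being of no consequence), which fixes the β-carbon as the only electrophilic site for the later 6-endo closure and protects the triple bond from bromide addition in step 8.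

**Step 8**
Reactants: 17 (2E,2'E)-1,1'-(3,3',4',6-tetramethoxybiphenyl-2,2'-diyl)bis[5-phenyl-3-(pyrrolidin-1-yl)pent-2-en-1-one]
Product: 18 6-hydroxy-5-[8-hydroxy-4-oxo-2-(2-phenylethyl)-4H-chromen-5-yl]-2-(2-phenylethyl)-4H-chromen-4-one
Conditions: BBr3 (12 equiv), CH2Cl2, −78 °C → rt; MeOH quench; then 2 M HCl, MeOH, 50 °C
Reagents that add atoms: none
Why: BBr3 cleavage of all four aryl methyl ethers, followed by the enaminone route to chromones, in which each phenol ortho to the acyl group closes a pyranone ring by 6-endo-trig addition–elimination at the β-carbon with loss of pyrrolidine; the other two phenols cannot reach an electrophilic carbon through a six-membered ring and should stay free.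

**Compound list**
1 | 2,3-dimethoxybenzaldehyde | COc1cccc(C=O)c1OC | starting material
2 | 6-bromo-2,3-dimethoxybenzaldehyde | COc1ccc(Br)c(C=O)c1OC | intermediate
3 | 1-bromo-2-(dimethoxymethyl)-3,4-dimethoxybenzene | COc1ccc(Br)c(C(OC)OC)c1OC | intermediate
4 | 2-bromo-1,4-dimethoxybenzene | COc1ccc(OC)c(Br)c1 | starting material
5 | N,N-dimethylformamide | CN(C)C=O | starting material
6 | [2-(dimethoxymethyl)-3,4-dimethoxyphenyl]lithium (not isolated) | [Li]c1ccc(OC)c(OC)c1C(OC)OC | intermediate
7 | (2-bromo-3,6-dimethoxyphenyl)lithium (not isolated) | [Li]c1c(Br)c(OC)ccc1OC | intermediate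
8 | 3,6-dimethoxybenzyne (1,2-didehydro-3,6-dimethoxybenzene, not isolated) | COC1=CC=C(OC)C#C1 | intermediate
9 | [2'-(dimethoxymethyl)-3,3',4',6-tetramethoxybiphenyl-2-yl]lithium (not isolated) | [Li]c1c(OC)ccc(OC)c1-c1ccc(OC)c(OC)c1C(OC)OC | intermediate
10 | lithium (dimethylamino)[2'-(dimethoxymethyl)-3,3',4',6-tetramethoxybiphenyl-2-yl]methanolate (not isolated, configuration undefined) | [Li]OC(N(C)C)c1c(OC)ccc(OC)c1-c1ccc(OC)c(OC)c1C(OC)OC | intermediate
11 | 2'-(dimethoxymethyl)-3,3',4',6-tetramethoxybiphenyl-2-carbaldehyde | O=Cc1c(OC)ccc(OC)c1-c1ccc(OC)c(OC)c1C(OC)OC | intermediate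
12 | 3,3',4',6-tetramethoxybiphenyl-2,2'-dicarbaldehyde | O=Cc1c(OC)ccc(OC)c1-c1ccc(OC)c(OC)c1C=O | intermediate
13 | 4-phenylbut-1-yne | C#CCCc1ccccc1 | starting material
14 | (4-phenylbut-1-yn-1-yl)lithium (not isolated) | [Li]C#CCCc1ccccc1 | intermediate
15 | 1,1'-(3,3',4',6-tetramethoxybiphenyl-2,2'-diyl)bis(5-phenylpent-2-yn-1-ol), diastereomer mixture, carbinol centres undefined | OC(C#CCCc1ccccc1)c1c(OC)ccc(OC)c1-c1ccc(OC)c(OC)c1C(O)C#CCCc1ccccc1 | intermediate
16 | 1,1'-(3,3',4',6-tetramethoxybiphenyl-2,2'-diyl)bis(5-phenylpent-2-yn-1-one) | O=C(C#CCCc1ccccc1)c1c(OC)ccc(OC)c1-c1ccc(OC)c(OC)c1C(=O)C#CCCc1ccccc1 | intermediate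
17 | (2E,2'E)-1,1'-(3,3',4',6-tetramethoxybiphenyl-2,2'-diyl)bis[5-phenyl-3-(pyrrolidin-1-yl)pent-2-en-1-one] | O=C(/C=C(/N1CCCC1)CCc1ccccc1)c1c(OC)ccc(OC)c1-c1ccc(OC)c(OC)c1C(=O)/C=C(/N1CCCC1)CCc1ccccc1 | intermediate
18 | 6-hydroxy-5-[8-hydroxy-4-oxo-2-(2-phenylethyl)-4H-chromen-5-yl]-2-(2-phenylethyl)-4H-chromen-4-one | O=c1cc(CCc2ccccc2)oc2ccc(O)c(-c3ccc(O)c4oc(CCc5ccccc5)cc(=O)c34)c12 | target

**Step count**
Total steps: 8. Longest linear sequence: 8 (from 2,3-dimethoxybenzaldehyde; compounds 4, 5 and 13 enter as purchased materials).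

**Steps most likely to fail**

1. Step 3. The aryne may be consumed by 7 or 9 instead of 6 (oligoarylation), halogen–lithium scrambling may occur if metallation of 4 is incomplete, or 9 may be protonated before formylation. Fallback, setting out from 3 and 4 and returning at 11: the biaryl bond is made by Suzuki–Miyaura coupling and the formyl carbon is installed beforehand. Aryllithium 6 (from 3, t-BuLi, −78 °C) is quenched with 2-isopropoxy-4,4,5,5-tetramethyl-1,3,2-dioxaborolane to give 2-[2-(dimethoxymethyl)-3,4-dimethoxyphenyl]-4,4,5,5-tetramethyl-1,3,2-dioxaborolane F1. Anion 7 (from 4, LiTMP, −78 °C) is quenched cold with DMF to give 2-bromo-3,6-dimethoxybenzaldehyde F2. Coupling of F1 and F2 with Pd(OAc)2, SPhos (2-dicyclohexylphosphino-2',6'-dimethoxybiphenyl) and K3PO4 in toluene/water at 90 °C should give 11.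

2. Step 8. The basic vinylogous amides may sequester BBr3 so that ether cleavage stops short, or the side chain may be lost by hydrolysis and retro-Claisen cleavage before ring closure. Fallback, setting out from 16 and returning at 18: the rings are closed first by electrophilic demethylative iodocyclization. ICl in CH2Cl2 at −78 °C → rt should give 3-iodo-5-[3-iodo-8-methoxy-4-oxo-2-(2-phenylethyl)-4H-chromen-5-yl]-6-methoxy-2-(2-phenylethyl)-4H-chromen-4-one F3. Zn dust in AcOH should remove both iodines to give 6-methoxy-5-[8-methoxy-4-oxo-2-(2-phenylethyl)-4H-chromen-5-yl]-2-(2-phenylethyl)-4H-chromen-4-one F4. BBr3 in CH2Cl2 on the robust bis-chromone then cleaves the two remaining methyl ethers to give 18.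

3. Step 5. After the first addition the alkoxide may close onto the neighbouring formyl group as a seven-membered lactol alkoxide, so that the second addition stalls, or hydride transfer may lead to a lactone. Fallback, setting out from 12 and returning at 16 (step 6 is then not needed): the acyl carbons are raised to the acid level. Pinnick oxidation (NaClO2, NaH2PO4, 2-methylbut-2-ene, t-BuOH/H2O) should give 3,3',4',6-tetramethoxybiphenyl-2,2'-dicarboxylic acid F5. Oxalyl chloride with cat. DMF, then N,O-dimethylhydroxylamine hydrochloride and Et3N, should give N2,N2'-dimethoxy-3,3',4',6-tetramethoxy-N2,N2'-dimethylbiphenyl-2,2'-dicarboxamide F6. Addition of lithium acetylide 14 (THF, −78 → 0 °C) to this bis-Weinreb amide stops at the chelated tetrahedral stage and should give bis-ynone 16 on work-up.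

**Further compounds**
F1 | step 3 | 2-[2-(dimethoxymethyl)-3,4-dimethoxyphenyl]-4,4,5,5-tetramethyl-1,3,2-dioxaborolane | COC(OC)c1c(B2OC(C)(C)C(C)(C)O2)ccc(OC)c1OC
F2 | step 3 | 2-bromo-3,6-dimethoxybenzaldehyde | O=Cc1c(Br)c(OC)ccc1OC
F3 | step 8 | 3-iodo-5-[3-iodo-8-methoxy-4-oxo-2-(2-phenylethyl)-4H-chromen-5-yl]-6-methoxy-2-(2-phenylethyl)-4H-chromen-4-one | O=c1c(I)c(CCc2ccccc2)oc2ccc(OC)c(-c3ccc(OC)c4oc(CCc5ccccc5)c(I)c(=O)c34)c12
F4 | step 8 | 6-methoxy-5-[8-methoxy-4-oxo-2-(2-phenylethyl)-4H-chromen-5-yl]-2-(2-phenylethyl)-4H-chromen-4-one | O=c1cc(CCc2ccccc2)oc2ccc(OC)c(-c3ccc(OC)c4oc(CCc5ccccc5)cc(=O)c34)c12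
F5 | step 5 | 3,3',4',6-tetramethoxybiphenyl-2,2'-dicarboxylic acid | OC(=O)c1c(OC)ccc(OC)c1-c1ccc(OC)c(OC)c1C(=O)O
F6 | step 5 | N2,N2'-dimethoxy-3,3',4',6-tetramethoxy-N2,N2'-dimethylbiphenyl-2,2'-dicarboxamide | CON(C)C(=O)c1c(OC)ccc(OC)c1-c1ccc(OC)c(OC)c1C(=O)N(C)OC
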